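## Structural features

Luteolin 7,3'-disulfate is a flavone. A benzo ring (ring A, C5–C8 with C4a and C8a) is fused along the C4a–C8a bond to a 4-pyranone (ring C, O1–C2=C3–C4=O), and C2 carries a catechol-derived phenyl ring (ring B) through the C2–C1' bond. The molecule is flat and has no stereocentre, so every selectivity question is one of regiochemistry or of chemoselectivity among four phenolic oxygens. These oxygens have four different roles: O5 is a free phenol hydrogen-bonded to the peri C4 carbonyl, O7 and O3' are sulfate half-esters, and O4', ortho to O3', is a free phenol. The aryl hydrogen sulfates are the fragile groups. They are strong acids, hydrolyse under acid catalysis, make the compound water-soluble, and do not tolerate strong acid, silylating agents or dissolving-metal conditions, so they must be introduced last. The real difficulty is therefore the differentiation of O3' from O4' in the catechol and of O7 from O5 in ring A, so that exactly O7 and O3' are bare when the sulfating agent is added. The key step exploits ring A. C5, C6, C7 and C8 form a 1,3-dioxygenated four-carbon unit attached to C4a and C8a, which is the pattern obtained when a ketene carbonyl (C5–OH) and a siloxyalkyne (C6 and C7–OSi) are annulated onto a C8a=C4a double bond. Ring A thus arrives with O5 free and chelated and O7 masked differently from it.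

## Logic of the disconnections

23 is traced to 21 (through 22) by putting a benzyl group on O4' and writing the sulfates as triethylammonium salts. The bond in question is O4'–CH2Ph. A benzyl ether is cut here because neutral hydrogenolysis is one of the few deprotections an aryl sulfate survives. The gain is that O4' stays masked during sulfation. The demand is that hydrogenolysis spares the C2=C3 bond and the S–O bonds, and that the acid form is generated only at the very end.

21 is traced to 20 by cutting the O7–S and O3'–S bonds. Sulfation is placed this late because everything before it can then be done on neutral, chromatographable material. The demand is discrimination of O7 and O3' from O5, which the hydrogen bond of O5 to the C4 carbonyl should provide.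

20 is traced to 19 by re-forming the O7–Si and O3'–Si bonds. The two oxygens that will be sulfated are exactly the two that carry the same silyl group, one brought in by the alkyne and one put on ring B earlier, so one fluoride treatment exposes both. The demand is only that the benzyl ether and the pyranone survive buffered fluoride.

19 is traced to 11 and 14 by cutting C8–C8a, C7–C8, C5–C6 and C4a–C5. This removes ring A completely and reduces the flavone to a monocyclic pyranone bearing ring B plus a two-carbon alkyne. It also explains why O5 and O7 are different from the moment they appear. The demand on the forward step is heavy: a Wolff rearrangement next to a pyranone chromophore, a regioselective [2+2] addition, and a 6π closure that must take place onto C4a.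

11 is traced to 9 by cutting the C=N bond at the diazo carbon. Diazo transfer to a methyl ketone is chosen over acylation of diazomethane with an acid chloride, which removes the most hazardous reagent of the sequence and two steps (ester hydrolysis and acid chloride formation). The demand is a single enolizable position, which 9 has.

9 is traced to 8 by cutting the O3'–Si bond. The phenol is silylated only after all strongly basic, alkoxide-releasing and acidic steps are over, so the aryl silyl ether never meets hydroxide or ethoxide.

14 is traced to 12 by cutting the O–Si bond and recognising the ethynolate as C4, C5 and O1 of the isoxazole. This gives the otherwise awkward parent ynolate from a stable heterocycle in one flask. The demand is silylation on oxygen and not on carbon.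

8 is traced to 4 and 5 by opening the pyranone at the ring O–C bond next to the acetyl group and cutting the C–C bond between that carbon and the neighbouring ring CH. The acetyl group is carried as a ketal of a pyruvate ester, so the six-carbon pyranone-plus-acetyl unit comes from a diketone and one non-enolizable ester. The demand is acylation at the terminal carbon of the diketone, which is its only site for a second deprotonation.

4 is traced to 2 and 3 by cutting the C2–C3 bond of the butanedione (Claisen condensation).

2 is traced to 1 by cutting the O4–CH2Ph bond. The demand is alkylation of the para phenol in preference to the meta phenol.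

## Other disconnections considered

Alternative 1: The cut is again in ring A but only at C4a–C5, by a biomimetic Claisen folding.
- Forward step: the hydroxypyrone A1 would be opened by Mg(OMe)2 to the triketo ester A2. The magnesium chelate should steer the methylene between the two ketones on the cinnamoyl side (future C4a) onto the ester carbonyl, and loss of methoxide and enolization would give chalcone A3. An iodine-mediated oxidative cyclization would then form ring C (flavone A4), and acid would remove the methoxymethyl group to reach 20, from which the endgame is the same.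
- In favour: it is ionic chemistry without light, diazo compounds or azides, and on safety and ease of scale-up it is the better plan. The chalcone-to-flavone oxidation is routine.
- Against: A2 can also fold in the aldol sense to a resorcylate-type ring, its enone is exposed to conjugate addition of methoxide, and A1 has to be assembled by polyanion chemistry of its own. Ring C is built after ring A, which costs the oxidation and a deprotection. The methoxymethyl ether needs a carcinogenic alkylating agent.
- Comparison: on structure the two plans are equal at the decisive point, because both rely on the O5 hydrogen bond during sulfation, although A3 delivers all three ring A oxygens undifferentiated. On step count the alternative is about equal. The chosen plan keeps the finished pyranone throughout and needs no oxidation-state adjustment.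

Alternative 2: The cut is in ring B, at C2'–C3' and C1'–C6'.
- Forward step: a Diels–Alder addition of the furan A6 to the alkyne of the ethynylchromone A5 would give the oxa-bridged adduct A7. This should ionize at the C6'–O bond, where the benzyloxy group stabilizes the cation as a vinylogous oxocarbenium ion, and aromatize to A8 with the bridging oxygen left as the 3'-OH.
- In favour: the 3'-OH/4'-OBn pattern comes out of the mechanism, which is more elegant than the selective benzylation of a catechol in step 1. The route is convergent.
- Against: the match of the nucleophilic furan carbon next to the benzyloxy group with the electrophilic alkyne terminus must hold. The dienophile is only weakly activated through the chromone, so heat or a Lewis acid would be needed, under which 3-alkoxyfurans decompose and cycloreversion competes. Both A5 and A6 need several steps each, and A8 still carries a methoxymethyl group to be removed before 20 is reached.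
- Comparison: on the catechol problem the alternative is the better. That problem is already solved cheaply in step 1, however, whereas the alternative does nothing for ring A. On mechanism both rest on a pericyclic cascade with an untried substrate pair. On step count the alternative is probably longer.

Alternative 3: The cut is in ring C, at C3–C4 and O1–C2.
- Forward step: the trivalent rhodium catalyst [(C5Me5)RhCl2]2 would activate the aldehyde C–H bond of salicylaldehyde A9 under direction of the phenol. The sulfoxonium ylide A10 would serve as a carbene source, migratory insertion would join the acyl carbon to the carbene carbon, and cyclodehydration would close the pyranone to A11. Acid would remove the three methoxymethyl groups to give 20.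
- In favour: acylmethylation and annulation of salicylaldehydes with aroyl sulfoxonium ylides is an established way to flavones. Both halves are short to make, so this is the most convergent plan. On precedent and on step count it is better than the chosen route.
- Against: it needs a precious metal and three methoxymethyl ethers, and the aldehyde of A9 is flanked by two ortho substituents, which may slow the C–H activation.
- Comparison: ring A is bought, not built, and the O5/O7 distinction again comes only from chelation, so structurally this is the equal of the chosen plan. The chosen plan is the more instructive construction but carries the higher risk.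

Key step: step 7

Remark on the target form: the target is taken as the free bis(hydrogen sulfate) exactly as drawn. Because aryl hydrogen sulfates hydrolyse under their own acidity, this form is generated only in the last operation and kept cold, and all earlier sulfated compounds are handled as triethylammonium salts.

Remark on sourcing: 3-phenylisoxazole and ethyl 2,2-diethoxypropanoate are taken to be purchasable. Flavone numbering (C2–C8a, primes for ring B) is used for all intermediates.

## Route

Step 1
Reactants: 1 3,4-dihydroxyacetophenone
Product: 2 1-[4-(benzyloxy)-3-hydroxyphenyl]ethan-1-one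
Conditions: BnBr (1.0 equiv), Li2CO3 (1.2 equiv), DMF, 50 °C
Reagents that add atoms: benzyl bromide, BrCc1ccccc1
Why: Williamson etherification; the 4-OH is para to the acetyl group and the more acidic phenol, so the weak base should ionize it preferentially and direct benzylation to O4, and the minor 3-O-benzyl and dibenzyl ethers are removed by crystallization or chromatography.

Step 2
Reactants: 2 1-[4-(benzyloxy)-3-hydroxyphenyl]ethan-1-one; 3 ethyl acetate
Product: 4 1-[4-(benzyloxy)-3-hydroxyphenyl]butane-1,3-dione
Conditions: NaH (4 equiv), EtOAc (5 equiv), THF, 0 °C to reflux; aq. HCl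
Reagents that add atoms: none
Why: Crossed Claisen condensation; after the phenol has become its sodium salt the ketone enolate is acylated by ethyl acetate, and deprotonation of the beta-diketone pulls the equilibrium forward while the phenoxide is a spectator.

Step 3
Reactants: 4 1-[4-(benzyloxy)-3-hydroxyphenyl]butane-1,3-dione; 5 ethyl 2,2-diethoxypropanoate
Product: 8 2-acetyl-6-[4-(benzyloxy)-3-hydroxyphenyl]-4H-pyran-4-one, via triketone ketal 6 (not isolated), via pyranone ketal 7 (not isolated)
Conditions: LiN(iPr)2 (4.2 equiv), THF, −78 to 0 °C; 5 (1.1 equiv), 0 to 25 °C; aq. HCl; crude in AcOH/H2O (9:1), H2SO4 (0.2 equiv), 60 °C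
Reagents that add atoms: water, O
Why: Acylation of a beta-diketone polyanion at its terminal carbon by a non-enolizable ester (Harris-type gamma-acylation) gives the 1,3,5-triketone, and acid cyclodehydrates it to the 4-pyranone in the classical way while the same aqueous acid hydrolyses the ketal to the acetyl group. Only the methyl terminus of 4 can carry the second carbanion, so the site of acylation is not in doubt.

Step 4
Reactants: 8 2-acetyl-6-[4-(benzyloxy)-3-hydroxyphenyl]-4H-pyran-4-one
Product: 9 2-acetyl-6-[4-(benzyloxy)-3-(triisopropylsilyloxy)phenyl]-4H-pyran-4-one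
Conditions: iPr3SiCl (1.3 equiv), imidazole (2.5 equiv), DMF, 25–40 °C
Reagents that add atoms: chlorotriisopropylsilane, CC(C)[Si](Cl)(C(C)C)C(C)C
Why: Imidazole-promoted silylation of a phenol; the silyl chloride with imidazole should not enolize the methyl ketone as a silyl triflate with an amine base would, and the triisopropylsilyl ether matches the group the alkyne delivers to O7, so one fluoride treatment later frees both oxygens.

Step 5
Reactants: 9 2-acetyl-6-[4-(benzyloxy)-3-(triisopropylsilyloxy)phenyl]-4H-pyran-4-one
Product: 11 2-(2-diazoacetyl)-6-[4-(benzyloxy)-3-(triisopropylsilyloxy)phenyl]-4H-pyran-4-one, via trifluoroacetyl diketone 10 (not isolated)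
Conditions: LiN(SiMe3)2 (1.1 equiv), THF, −78 °C; CF3CO2CH2CF3 (1.2 equiv), −78 °C; aq. HCl; then 4-acetamidobenzenesulfonyl azide (1.5 equiv), Et3N (1.5 equiv), H2O (1 equiv), MeCN, 25 °C
Reagents that add atoms: 4-acetamidobenzenesulfonyl azide, CC(=O)Nc1ccc(cc1)S(=O)(=O)N=[N+]=[N-]
Why: Detrifluoroacetylative diazo transfer (Danheiser protocol); the kinetic lithium enolate of the only enolizable position is C-trifluoroacetylated, and the activated diketone takes the diazo group from the sulfonyl azide while the trifluoroacetyl group leaves on the sulfonamide nitrogen. A shelf-stable, non-volatile azide thus replaces the acid chloride–diazomethane sequence.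

Step 6
Reactants: 12 3-phenylisoxazole
Product: 14 (triisopropylsilyloxy)ethyne, via lithium ethynolate 13 (not isolated)
Conditions: n-BuLi (1.05 equiv), THF, −78 to 0 °C; iPr3SiOSO2CF3 (1.0 equiv), −78 to 0 °C; bulb-to-bulb distillation
Reagents that add atoms: triisopropylsilyl trifluoromethanesulfonate, CC(C)[Si](C(C)C)(C(C)C)OS(=O)(=O)C(F)(F)F
Why: Lithiation of a 3-arylisoxazole at C5 triggers cycloreversion to the nitrile and lithium ethynolate (Schöllkopf fragmentation); a hard, bulky silyl triflate is expected to silylate an ynolate on oxygen, as in the Kowalski preparation of siloxyalkynes, whereas small silyl chlorides give silylketenes.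

Step 7
Reactants: 11 2-(2-diazoacetyl)-6-[4-(benzyloxy)-3-(triisopropylsilyloxy)phenyl]-4H-pyran-4-one; 14 (triisopropylsilyloxy)ethyne
Product: 19 4'-O-benzyl-7,3'-bis-O-(triisopropylsilyl)luteolin, via ketene 15 (not isolated), via cyclobutenone 16 (not isolated), via dienylketene 17 (not isolated), via cyclohexadienone 18 (not isolated)
Conditions: 14 (2.5 equiv), hν (440 nm LED, flow coil), ClCH2CH2Cl (degassed), 25 °C; then 80 °C
Reagents that add atoms: none
Why: Proposed new method: excitation of the diazoketone in its weak long-wavelength band, where the arylpyranone should be nearly transparent, is expected to expel N2 and shift the pyranonyl carbon to the carbene centre (Wolff rearrangement, bond C8–C8a), giving ketene 15, which is a vinylketene because its alpha carbon sits on the C8a=C4a double bond of the pyranone. The electron-rich alkyne 14 should add across the ketene C=C bond in a polar stepwise [2+2] cycloaddition, its unsubstituted carbon attacking the ketene carbonyl carbon (C5–C6) and the siloxy-bearing carbon closing onto the alpha carbon (C7–C8), so only the 3-siloxy-4-pyranonylcyclobutenone 16 can form. At 80 °C 16 should open by reversible conrotatory 4π cleavage of its C5–C8 bond to dienylketene 17, and the isomer with ketenyl and pyranonyl groups cis closes ring A as a six-membered carbocycle by disrotatory 6π electrocyclization (bond C4a–C5); dienone 18 then enolizes to the chelated 5-phenol 19. The closest known reaction type is the photo-Wolff form of the Danheiser benzannulation of aryl and heteroaryl diazomethyl ketones with siloxyalkynes; a 4-pyranone double bond as the ene component and an alkyne without a carbon substituent are the untried elements. No stereocentre is formed. The 7-OSi/5-OH regiochemistry follows from the polarity of the ynol ether, and the site of ring closure is fixed because C4a is the only carbon neighbour of C8a in the ring, the other neighbour being O1. Excess 14 is meant to outrun ketene dimerization and acylation of the product phenol, whose nucleophilicity is in any case lowered by its hydrogen bond to the C4 carbonyl.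

Step 8
Reactants: 19 4'-O-benzyl-7,3'-bis-O-(triisopropylsilyl)luteolin
Product: 20 4'-O-benzylluteolin
Conditions: Bu4NF (2.5 equiv), AcOH (2.5 equiv), THF, 0 °C
Reagents that add atoms: none
Why: Fluoride-mediated cleavage of aryl silyl ethers; acetic acid buffers the phenoxides so that the pyranone ring and the benzyl ether are left alone.

Step 9
Reactants: 20 4'-O-benzylluteolin
Product: 21 bis(triethylammonium) 4'-O-benzylluteolin 7,3'-disulfate
Conditions: SO3·NEt3 (5 equiv), Et3N (3 equiv), DMF, 40 °C; SiO2, CH2Cl2/MeOH/Et3N
Reagents that add atoms: sulfur trioxide–triethylamine complex, CC[N+](CC)(CC)S(=O)(=O)[O-]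
Why: O-Sulfonation of phenols by an amine–SO3 complex; the 7- and 3'-hydroxyls react, whereas the 5-OH is held in a six-membered hydrogen bond to the C4 carbonyl and is far less nucleophilic, so the reaction should stop at the disulfate. As a lipophilic triethylammonium salt the product can be chromatographed.

Step 10
Reactants: 21 bis(triethylammonium) 4'-O-benzylluteolin 7,3'-disulfate
Product: 23 luteolin 7,3'-disulfate, via bis(triethylammonium) luteolin 7,3'-disulfate 22 (not isolated)
Conditions: H2 (1 atm), Pd/C (10 wt%), MeOH/H2O (4:1), 25 °C; filter; sulfonic acid resin (H+ form), H2O, 0 °C; freeze-dry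
Reagents that add atoms: none
Why: Catalytic hydrogenolysis of an aryl benzyl ether under neutral conditions, which aryl sulfate salts tolerate and which should leave the C2=C3 bond of the flavone alone at 1 atm; a brief cold passage through the acid resin exchanges triethylammonium for protons and gives the acid form drawn.

## Compound list

1 | 3,4-dihydroxyacetophenone | CC(=O)c1ccc(O)c(O)c1 | starting material
2 | 1-[4-(benzyloxy)-3-hydroxyphenyl]ethan-1-one | CC(=O)c1ccc(OCc2ccccc2)c(O)c1 | intermediate
3 | ethyl acetate | CCOC(C)=O | starting material
4 | 1-[4-(benzyloxy)-3-hydroxyphenyl]butane-1,3-dione | CC(=O)CC(=O)c1ccc(OCc2ccccc2)c(O)c1 | intermediate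
5 | ethyl 2,2-diethoxypropanoate | CCOC(=O)C(C)(OCC)OCC | starting material
6 | 1-[4-(benzyloxy)-3-hydroxyphenyl]-6,6-diethoxyheptane-1,3,5-trione | CCOC(C)(OCC)C(=O)CC(=O)CC(=O)c1ccc(OCc2ccccc2)c(O)c1 | intermediate (not isolated)
7 | 2-[4-(benzyloxy)-3-hydroxyphenyl]-6-(1,1-diethoxyethyl)-4H-pyran-4-one | CCOC(C)(OCC)c1cc(=O)cc(-c2ccc(OCc3ccccc3)c(O)c2)o1 | intermediate (not isolated)
8 | 2-acetyl-6-[4-(benzyloxy)-3-hydroxyphenyl]-4H-pyran-4-one | CC(=O)c1cc(=O)cc(-c2ccc(OCc3ccccc3)c(O)c2)o1 | intermediate
9 | 2-acetyl-6-[4-(benzyloxy)-3-(triisopropylsilyloxy)phenyl]-4H-pyran-4-one | CC(=O)c1cc(=O)cc(-c2ccc(OCc3ccccc3)c(O[Si](C(C)C)(C(C)C)C(C)C)c2)o1 | intermediate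
10 | 1-{6-[4-(benzyloxy)-3-(triisopropylsilyloxy)phenyl]-4-oxo-4H-pyran-2-yl}-4,4,4-trifluorobutane-1,3-dione | O=C(CC(=O)C(F)(F)F)c1cc(=O)cc(-c2ccc(OCc3ccccc3)c(O[Si](C(C)C)(C(C)C)C(C)C)c2)o1 | intermediate (not isolated)
11 | 2-(2-diazoacetyl)-6-[4-(benzyloxy)-3-(triisopropylsilyloxy)phenyl]-4H-pyran-4-one | [N-]=[N+]=CC(=O)c1cc(=O)cc(-c2ccc(OCc3ccccc3)c(O[Si](C(C)C)(C(C)C)C(C)C)c2)o1 | intermediate
12 | 3-phenylisoxazole | c1ccc(-c2ccon2)cc1 | starting material
13 | lithium ethynolate | [Li+].[O-]C#C | intermediate (not isolated)
14 | (triisopropylsilyloxy)ethyne | C#CO[Si](C(C)C)(C(C)C)C(C)C | intermediate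
15 | {6-[4-(benzyloxy)-3-(triisopropylsilyloxy)phenyl]-4-oxo-4H-pyran-2-yl}ketene | O=C=Cc1cc(=O)cc(-c2ccc(OCc3ccccc3)c(O[Si](C(C)C)(C(C)C)C(C)C)c2)o1 | intermediate (not isolated)
16 | 4-{6-[4-(benzyloxy)-3-(triisopropylsilyloxy)phenyl]-4-oxo-4H-pyran-2-yl}-3-(triisopropylsilyloxy)cyclobut-2-en-1-one (racemic) | O=C1C=C(O[Si](C(C)C)(C(C)C)C(C)C)C1c1cc(=O)cc(-c2ccc(OCc3ccccc3)c(O[Si](C(C)C)(C(C)C)C(C)C)c2)o1 | intermediate (not isolated)
17 | (3E)-4-{6-[4-(benzyloxy)-3-(triisopropylsilyloxy)phenyl]-4-oxo-4H-pyran-2-yl}-3-(triisopropylsilyloxy)buta-1,3-dien-1-one (ketenyl and pyranonyl groups cis) | O=C=C/C(O[Si](C(C)C)(C(C)C)C(C)C)=C\c1cc(=O)cc(-c2ccc(OCc3ccccc3)c(O[Si](C(C)C)(C(C)C)C(C)C)c2)o1 | intermediate (not isolated)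
18 | 2-[4-(benzyloxy)-3-(triisopropylsilyloxy)phenyl]-7-(triisopropylsilyloxy)-4aH-chromene-4,5-dione (racemic) | O=C1C=C(O[Si](C(C)C)(C(C)C)C(C)C)C=C2OC(c3ccc(OCc4ccccc4)c(O[Si](C(C)C)(C(C)C)C(C)C)c3)=CC(=O)C12 | intermediate (not isolated)
19 | 4'-O-benzyl-7,3'-bis-O-(triisopropylsilyl)luteolin; 2-[4-(benzyloxy)-3-(triisopropylsilyloxy)phenyl]-5-hydroxy-7-(triisopropylsilyloxy)-4H-chromen-4-one | O=c1cc(-c2ccc(OCc3ccccc3)c(O[Si](C(C)C)(C(C)C)C(C)C)c2)oc2cc(O[Si](C(C)C)(C(C)C)C(C)C)cc(O)c12 | intermediate
20 | 4'-O-benzylluteolin; 2-[4-(benzyloxy)-3-hydroxyphenyl]-5,7-dihydroxy-4H-chromen-4-one | O=c1cc(-c2ccc(OCc3ccccc3)c(O)c2)oc2cc(O)cc(O)c12 | intermediate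
21 | bis(triethylammonium) 4'-O-benzylluteolin 7,3'-disulfate | O=c1cc(-c2ccc(OCc3ccccc3)c(OS(=O)(=O)[O-])c2)oc2cc(OS(=O)(=O)[O-])cc(O)c12.CC[NH+](CC)CC.CC[NH+](CC)CC | intermediate
22 | bis(triethylammonium) luteolin 7,3'-disulfate | O=c1cc(-c2ccc(O)c(OS(=O)(=O)[O-])c2)oc2cc(OS(=O)(=O)[O-])cc(O)c12.CC[NH+](CC)CC.CC[NH+](CC)CC | intermediate (not isolated)
23 | luteolin 7,3'-disulfate; 5-hydroxy-2-[4-hydroxy-3-(sulfooxy)phenyl]-4-oxo-4H-chromen-7-yl hydrogen sulfate | O=c1cc(-c2ccc(O)c(OS(=O)(=O)O)c2)oc2cc(OS(=O)(=O)O)cc(O)c12 | target

## Step count and least certain steps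

Total step count: 10. Longest linear sequence: 9 steps (steps 1–5 and 7–10, from 1). Step 6 is a one-step side branch.

Step 7 (key step, new substrate class).
- What may go wrong: the arylpyranone chromophore may absorb or sensitize, giving photoisomerization of the pyranone instead of clean nitrogen loss. The carbene may be trapped before the electron-poor pyranonyl group migrates. The sequence may stall at the cyclobutenone because the 6π closure has to interrupt the conjugation of the pyranone. The unhindered alkyne may oligomerize. The ketene may acylate the product phenol.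
- Fallback (known chemistry only): it sets out from 2. Claisen condensation of 2 with diethyl carbonate (NaH, THF) would give ethyl 3-[4-(benzyloxy)-3-hydroxyphenyl]-3-oxopropanoate F1. Heating F1 with benzene-1,3,5-triol without solvent (about 240 °C, microwave; Mentzer pyrone synthesis) would proceed through the acylketene formed by loss of ethanol, C-acylation of the triol and cyclodehydration. This would give 20 directly, and the route is rejoined at 20 before step 9. The fallback gives up the ring A construction altogether and is shorter.

Step 6.
- What may go wrong: silylation of the ambident ethynolate on carbon instead of oxygen, and loss of the volatile, acid-sensitive product while it is separated from benzonitrile.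
- Fallback: it sets out from 11 and a differently made alkyne. Ethynyltrimethylsilane would be lithiated (n-BuLi) and oxidized to the silyl ynolate with LiOOtBu (Julia-type acetylide oxidation). O-silylation with iPr3SiOSO2CF3 would give 1-(triisopropylsilyloxy)-2-(trimethylsilyl)ethyne F2, a less volatile and sterically protected alkyne. Benzannulation of 11 with F2 under the conditions of step 7 would give 4'-O-benzyl-7,3'-bis-O-(triisopropylsilyl)-6-(trimethylsilyl)luteolin F3. Ipso-protodesilylation of the very electron-rich C6 (CF3CO2H, CH2Cl2, 0 °C) would return to the route at 19.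

Step 3.
- What may go wrong: incomplete formation or poor solubility of the phenoxide–diketone trianion, O-acylation instead of C-acylation, slow hydrolysis of the ketal next to the electron-poor pyranone, or acid-induced loss of the benzyl ether during prolonged heating.
- Fallback: it sets out from 4 and follows the oxalate route.
  - Condensation of 4 with diethyl oxalate (NaOEt, EtOH) and acid cyclization (HCl, EtOH) would give ethyl 6-[4-(benzyloxy)-3-hydroxyphenyl]-4-oxo-4H-pyran-2-carboxylate F4.
  - Silylation (iPr3SiCl, imidazole) would give ethyl 6-[4-(benzyloxy)-3-(triisopropylsilyloxy)phenyl]-4-oxo-4H-pyran-2-carboxylate F5.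
  - Brief saponification of this activated ester (LiOH, 1.05 equiv, THF/H2O, 0 °C) would give 6-[4-(benzyloxy)-3-(triisopropylsilyloxy)phenyl]-4-oxo-4H-pyran-2-carboxylic acid F6.
  - Oxalyl chloride with catalytic DMF would give 6-[4-(benzyloxy)-3-(triisopropylsilyloxy)phenyl]-4-oxo-4H-pyran-2-carbonyl chloride F7.
  - Acylation of (trimethylsilyl)diazomethane (MeCN/THF, 0 °C), which is toxic but not explosive, would return to the route at 11.
  - This detour also bypasses steps 4 and 5, so it covers a failure of the diazo transfer as well.

Step 9.
- What may go wrong: incomplete sulfation of the 3'-OH, which is crowded by the neighbouring benzyloxy group, and, if forced, partial sulfation of O5. Mono-, di- and trisulfates would be hard to separate.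
- Fallback: it sets out from 20 and introduces the sulfates as neutral diesters. 2,2,2-Trichloroethyl chlorosulfate (Et3N, 4-dimethylaminopyridine, THF) would give 4'-O-benzylluteolin 7,3'-bis(2,2,2-trichloroethyl sulfate) F8, which can be purified on silica and characterized as an ordinary organic compound. Transfer hydrogenolysis (Pd/C, HCO2NH4, MeOH) would remove both trichloroethyl groups and the benzyl ether in one operation to give diammonium luteolin 7,3'-disulfate F9. The cold acid-resin exchange of step 10 would then return to the route at 23.

## Further compounds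

F1 | step 7 | ethyl 3-[4-(benzyloxy)-3-hydroxyphenyl]-3-oxopropanoate | CCOC(=O)CC(=O)c1ccc(OCc2ccccc2)c(O)c1
F2 | step 6 | 1-(triisopropylsilyloxy)-2-(trimethylsilyl)ethyne | C[Si](C)(C)C#CO[Si](C(C)C)(C(C)C)C(C)C
F3 | step 6 | 4'-O-benzyl-7,3'-bis-O-(triisopropylsilyl)-6-(trimethylsilyl)luteolin | O=c1cc(-c2ccc(OCc3ccccc3)c(O[Si](C(C)C)(C(C)C)C(C)C)c2)oc2cc(O[Si](C(C)C)(C(C)C)C(C)C)c([Si](C)(C)C)c(O)c12
F4 | step 3 | ethyl 6-[4-(benzyloxy)-3-hydroxyphenyl]-4-oxo-4H-pyran-2-carboxylate | CCOC(=O)c1cc(=O)cc(-c2ccc(OCc3ccccc3)c(O)c2)o1
F5 | step 3 | ethyl 6-[4-(benzyloxy)-3-(triisopropylsilyloxy)phenyl]-4-oxo-4H-pyran-2-carboxylate | CCOC(=O)c1cc(=O)cc(-c2ccc(OCc3ccccc3)c(O[Si](C(C)C)(C(C)C)C(C)C)c2)o1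
F6 | step 3 | 6-[4-(benzyloxy)-3-(triisopropylsilyloxy)phenyl]-4-oxo-4H-pyran-2-carboxylic acid | OC(=O)c1cc(=O)cc(-c2ccc(OCc3ccccc3)c(O[Si](C(C)C)(C(C)C)C(C)C)c2)o1
F7 | step 3 | 6-[4-(benzyloxy)-3-(triisopropylsilyloxy)phenyl]-4-oxo-4H-pyran-2-carbonyl chloride | ClC(=O)c1cc(=O)cc(-c2ccc(OCc3ccccc3)c(O[Si](C(C)C)(C(C)C)C(C)C)c2)o1
F8 | step 9 | 4'-O-benzylluteolin 7,3'-bis(2,2,2-trichloroethyl sulfate) | O=c1cc(-c2ccc(OCc3ccccc3)c(OS(=O)(=O)OCC(Cl)(Cl)Cl)c2)oc2cc(OS(=O)(=O)OCC(Cl)(Cl)Cl)cc(O)c12
F9 | step 9 | diammonium luteolin 7,3'-disulfate | O=c1cc(-c2ccc(O)c(OS(=O)(=O)[O-])c2)oc2cc(OS(=O)(=O)[O-])cc(O)c12.[NH4+].[NH4+]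
A1 | alternative 1 | 6-{(3E)-4-[4-(benzyloxy)-3-(methoxymethoxy)phenyl]-2-oxobut-3-en-1-yl}-4-hydroxy-2H-pyran-2-one | O=C(/C=C/c1ccc(OCc2ccccc2)c(OCOC)c1)Cc1cc(O)cc(=O)o1
A2 | alternative 1 | methyl (8E)-9-[4-(benzyloxy)-3-(methoxymethoxy)phenyl]-3,5,7-trioxonon-8-enoate | COC(=O)CC(=O)CC(=O)CC(=O)/C=C/c1ccc(OCc2ccccc2)c(OCOC)c1
A3 | alternative 1 | (E)-3-[4-(benzyloxy)-3-(methoxymethoxy)phenyl]-1-(2,4,6-trihydroxyphenyl)prop-2-en-1-one | O=C(/C=C/c1ccc(OCc2ccccc2)c(OCOC)c1)c1c(O)cc(O)cc1O
A4 | alternative 1 | 4'-O-benzyl-3'-O-(methoxymethyl)luteolin | O=c1cc(-c2ccc(OCc3ccccc3)c(OCOC)c2)oc2cc(O)cc(O)c12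
A5 | alternative 2 | 2-ethynyl-5-hydroxy-7-(methoxymethoxy)-4H-chromen-4-one | C#Cc1cc(=O)c2c(O)cc(OCOC)cc2o1
A6 | alternative 2 | 3-(benzyloxy)furan | c1ccc(COc2ccoc2)cc1
A7 | alternative 2 | 2-[5-(benzyloxy)-7-oxabicyclo[2.2.1]hepta-2,5-dien-2-yl]-5-hydroxy-7-(methoxymethoxy)-4H-chromen-4-one (racemic) | O=c1cc(C2=CC3OC2C=C3OCc4ccccc4)oc5cc(OCOC)cc(O)c15
A8 | alternative 2 | 4'-O-benzyl-7-O-(methoxymethyl)luteolin | O=c1cc(-c2ccc(OCc3ccccc3)c(O)c2)oc2cc(OCOC)cc(O)c12
A9 | alternative 3 | 2-hydroxy-4,6-bis(methoxymethoxy)benzaldehyde | O=Cc1c(O)cc(OCOC)cc1OCOC
A10 | alternative 3 | dimethylsulfoxonium 2-[4-(benzyloxy)-3-(methoxymethoxy)phenyl]-2-oxoethylide | CS(C)(=O)=CC(=O)c1ccc(OCc2ccccc2)c(OCOC)c1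
A11 | alternative 3 | 4'-O-benzyl-5,7,3'-tris-O-(methoxymethyl)luteolin | O=c1cc(-c2ccc(OCc3ccccc3)c(OCOC)c2)oc2cc(OCOC)cc(OCOC)c12
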